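## The problem

The target 24 is a trimer of three flavan-3-ol units joined head to tail by two C4→C8 bonds: a gallocatechin unit on top (2R,3S, pyrogallol ring B), a catechin unit in the middle (2R,3S) and an ent-catechin unit at the bottom (2S,3R). Four of its eight stereocentres (C2 and C3 of the top and bottom units) can be bought with the monomers. Top C4 carries its aryl group trans to the C3 oxygen, which is what a C4 cation of a 2,3-trans flavan gives when it is captured anti to the C3 substituent. The middle unit is the difficulty: its C4 aryl group (bottom ring A) is cis to the C3 oxygen while the C2 aryl group is trans to both. Cation chemistry at middle C4 would give the trans epimer, and neither the top nor the bottom stereocentres lie close enough to bias this pair, which sits between two phloroglucinol rings. Once C3 and C4 are cis, however, they share one face of ring C and can together direct what is done at C2. The molecule has thirteen phenolic hydroxyls including an air- and base-sensitive pyrogallol, C2 centres that epimerise in base while the phenols are free, and two diarylmethine interflavan bonds that protic acid cleaves; all hydroxyls therefore need one protecting group that leaves under neutral conditions at the very end. The enabling feature is in the middle unit: O1, C8a, C4a and C4 are the atoms of an o-quinone methide whose methide carbon is the diarylmethine C4, and the remaining pair C2–C3, with oxygen on C3 and C2 bound to O1, is a two-carbon unit at the oxidation level of an alkoxyketene. Ring C of the middle unit can thus be closed as a lactone in one [4+2]-type event.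

## Retrosynthesis

**Unmasking.** The sixteen O–benzyl bonds of 23 are cut last, so that 24 appears in one neutral hydrogenolysis. Benzyl is the only common phenol protecting group that survives organolithium reagents, Lewis acids and aluminium hydride reduction and still leaves without acid or base. Acyl groups would not survive the carbanion and hydride steps, and methyl ethers could not be removed from this skeleton. Compound 23 is no simpler in skeleton, but it is robust.

**Middle C2–aryl bond.** In 23 the bond between middle C2 and its catechol ring is cut, giving the lactol acetate 19 and the aryl nucleophile 22 (from bromide 20 through 21). This cut is preferred to adding the aryl group to the lactone carbonyl and reducing afterwards: a hydride would enter the open face of the 2-aryl oxocarbenium ion and leave the aryl group cis to C3–O, the wrong epimer. With the aryl group as the nucleophile, the cis pair at C3/C4 pushes it to the opposite face and gives the 2,3-trans relation of catechin. The precursor lacks ring B and one stereocentre. The forward reaction must show high facial selectivity and an aryl transfer faster than capture of the cation by the electron-rich rings of the substrate.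

**Oxidation level of C2.** Acetate 19 is traced to lactone 17 through the aluminium hemiacetal 18. No skeletal bond is cut. The forward step must stop at the lactol level and must not release the open-chain α-benzyloxy aldehyde in the presence of base, since C3 would then epimerise. The hemiacetal is therefore acylated as it is formed.

**Middle ring C (key cut).** In 17 the bonds C3–C4 and O1–C2 are cut, which leads to the o-quinone methide 15 and benzyloxyketene 16, and behind them to the benzhydrol 13 and the acid chloride 14. The neighbouring cut, C4–C8 of the bottom unit by cation arylation, is the standard interflavan disconnection but gives the 3,4-trans epimer. The chosen cut forms the crowded C4 centre with a small carbon nucleophile under catalyst control, in a reaction whose kinetic product is the cis lactone. Two stereocentres and one ring disappear, and the carbinol centre of 13 need not be controlled because both epimers give 15. The forward reaction must deliver cis diastereoselectivity, absolute control of the new pair, and C–C bond formation ahead of any O-acylation of the phenol.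

**Methide carbon to bottom C8.** In 13 the bond between the carbinol carbon (future middle C4) and bottom C8 is cut as a carbonyl addition, giving the salicylaldehyde 7 and the aryllithium 12 (from bromide 11). A Friedel–Crafts union would leave C8 against C6 of the bottom unit open and would expose an acid-sensitive benzhydrol to acid; the position of the bromine fixes the regiochemistry instead. The two fragments are of similar size, so this is the convergent point of the route. The forward reaction must add a di-ortho-substituted aryllithium to a hindered, electron-rich aldehyde.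

**Top C4 to middle ring A.** The formyl carbon of 7 is removed to give phenol 6, and in 6 the bond from top C4 to the phenol ring is cut, giving the C4-activated gallocatechin 4 and 3,5-bis(benzyloxy)phenol 5. Here the conventional cation coupling is kept, because the 3,4-trans relation it produces is the one the top unit needs. The nucleophile is only ring A of the middle unit, since its ring C is built later. The forward steps must direct the arylation and then the formylation to the two ortho positions of the phenol. Compound 4 comes from (+)-gallocatechin 1 through 2 and 3 by phenol benzylation, C4 oxidation and benzylation of the C3 hydroxyl.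

**Bottom unit.** Bromide 11 is traced through 10 and 9 to (−)-catechin 8 by cutting the C8–Br bond and the benzyl ethers. Each forward step is a standard operation on a catechin monomer.

## Roads not taken

Alternative 1: The cut goes through bottom ring A itself: bond C4a–C8a is opened and the aromatic ring is traced back to a triketide chain. The forward key step is a base-induced Dieckmann-type closure of A2, a γ-lactone cis-fused across middle O3 and C4 whose α-carbon carries a C(=O)CH2C(=O)CH2CO2Me chain. The terminal malonyl methylene attacks the lactone carbonyl, middle O3 leaves as the alkoxide, and enolisation gives the methyl 2,4,6-trihydroxybenzoate ring of A1.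

- Merits: the five-membered lactone of A2 can only be cis-fused, so the 3,4-cis relation is enforced by geometry and not by a kinetic preference. No Friedel–Crafts regiochemistry arises, and middle C3–OH emerges free and distinguished. In this respect the road is better than the chosen one.
- Weak points: A1 holds only the middle unit and ring A of the bottom unit. The bottom pyran ring with its 2S,3R centres and catechol ring must still be built from the ester carbon. The two phenols flanking that ester would close to the 8-linked and the 6-linked isomer alike. The top unit must then be attached at middle C8 in competition with more accessible nucleophilic positions. The polyketone chain also has several acidic sites and can fold by aldol instead of Claisen condensation.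
- Comparison: the chosen plan sets three intact monomer units, one convergent union and thirteen steps against the geometric certainty of A2. Its cis relation rests on catalyst control, backed by a fallback.

Alternative 2: The cut removes top C3–O and C4–C4a, so that the top pyran is made last. The forward key step is epoxidation of the E-alkene of the aryl allyl ether A4, followed in the same pot by attack of the 3,5-bis(benzyloxy)phenoxy ring on the benzylic oxirane carbon, giving A3 with a free top C3–OH.

- Merits: the top unit is made from simple aromatics, so no scarce gallocatechin is needed. Both ortho positions of the phenoxy ring are equivalent and the para position cannot reach, so the arylation has no regiochemical question, where step 4 of the chosen route has one. Anti opening of a trans epoxide gives the 3,4-trans relation by mechanism. In these respects the road is as good or better.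
- Weak points: A4 must already contain the 3,4-cis junction between the middle and bottom units, so the real difficulty is only moved into the synthesis of A4. The epoxide face must be chosen by a reagent on a hindered, very electron-rich alkene in the presence of seven stereocentres. The oxirane carbon next to a trioxygenated ring ionises readily, which erodes the stereospecific opening. The doubly activated C2–O bond of A4 can ionise and racemise, and electrophilic oxidants meet nine electron-rich rings.
- Comparison: the chosen plan takes all three top stereocentres from the chiral pool and from substrate control, uses no oxidant after step 2, and solves the cis junction directly.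

Alternative 3: The cut removes top C3–C4 and O1–C2. The forward key step dehydrates the benzhydrol A6 to an o-quinone methide, which adds to the E-styrylboronate A7 in a hetero-Diels–Alder reaction to give A5 with a pinacolboryl group at top C3; oxidation of the C–B bond with retention would follow.

- Merits: it uses the same o-quinone methide logic as the chosen plan and is highly convergent, closing the top ring in the last C–C bond-forming step. The alkene geometry is carried into the 2,3-trans relation, and no gallocatechin is needed. In convergence it is at least equal to the chosen plan.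
- Weak points: a vinylboronate is a reluctant partner for an electron-poor heterodiene. No catalyst or chiral-pool element fixes the absolute sense of the three new top stereocentres against the five already present, so diastereomers are expected. The endo/exo preference that decides the 3,4 relation is uncertain. As in Alternative 2, A6 must already contain the 3,4-cis middle unit.
- Comparison: the chosen plan uses its one quinone methide annulation on the bond that no conventional method sets and buys the top stereocentres. It pays for this with the regiochemical question of step 4 and a linear passage through the top unit.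

Key step: step 10

Remark: 13 is carried as both carbinol epimers, 19 as both anomers and 15 without assigned geometry at the exocyclic double bond, because each of these elements is erased in the next bond-forming event.
Remark: 1, 5, 8, 14 and 20 are taken as purchasable.

Step 1
Reactants: 1 (+)-gallocatechin
Product: 2 5,7,3′,4′,5′-penta-O-benzyl-(+)-gallocatechin [(2R,3S), free 3-OH]
Conditions: BnBr, K2CO3, DMF, 0 °C → rt, under Ar
Reagents that add atoms: benzyl bromide, BrCc1ccccc1
Why: Williamson etherification; carbonate deprotonates only the five phenols, so the C3 alcohol stays free, and exclusion of air protects the pyrogallol phenoxide and the C2 centre.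

Step 2
Reactants: 2 5,7,3′,4′,5′-penta-O-benzyl-(+)-gallocatechin
Product: 3 (2R,3S,4S)-5,7-bis(benzyloxy)-4-(2-ethoxyethoxy)-2-[3,4,5-tris(benzyloxy)phenyl]chroman-3-ol
Conditions: DDQ, 2-ethoxyethanol, CH2Cl2, rt
Reagents that add atoms: 2-ethoxyethanol, CCOCCO
Why: Benzylic oxidation by hydride abstraction: DDQ removes hydride from C4, and the alcohol captures the cation stabilised by ring A trans to the C2 aryl group; this acetal-like centre is erased again in step 4.

Step 3
Reactants: 3 the 4-(2-ethoxyethoxy) alcohol
Product: 4 (2R,3S,4S)-3,5,7-tris(benzyloxy)-4-(2-ethoxyethoxy)-2-[3,4,5-tris(benzyloxy)phenyl]chromane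
Conditions: NaH, BnBr, DMF, 0 °C → rt
Reagents that add atoms: benzyl bromide, BrCc1ccccc1
Why: Williamson etherification of the secondary alkoxide; with all phenols already etherified there is no phenoxide that could open ring C, so C2 is safe, and the C4 ether is inert to base.

Step 4
Reactants: 4 the C4-activated hexa-O-benzylgallocatechin; 5 3,5-bis(benzyloxy)phenol
Product: 6 3,5-bis(benzyloxy)-2-[(2R,3S)-3,5,7-tris(benzyloxy)-2-(3,4,5-tris(benzyloxy)phenyl)chroman-4-yl]phenol, aryl group at C4 trans to the 3-benzyloxy group (4α)
Conditions: 5 (3 equiv), BF3·OEt2, CH2Cl2, −78 → −20 °C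
Reagents that add atoms: none
Why: Friedel–Crafts C-arylation of a phenol by the C4 cation released from the acetal; two ortho carbons compete with one para carbon that is flanked by two benzyloxy groups, and any aryl ether formed by O-attack re-ionises and migrates to the ortho carbon. The phenol enters anti to the C3 benzyloxy group, which sets top C4 in the 3,4-trans sense.

Step 5
Reactants: 6 the 2-(flavan-4-yl)phenol
Product: 7 4,6-bis(benzyloxy)-2-hydroxy-3-[(2R,3S)-3,5,7-tris(benzyloxy)-2-(3,4,5-tris(benzyloxy)phenyl)chroman-4α-yl]benzaldehyde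
Conditions: MgCl2, Et3N, (CH2O)n, THF, reflux
Reagents that add atoms: formaldehyde (as paraformaldehyde), C=O
Why: Casnati–Skattebøl ortho-formylation: the magnesium phenoxide delivers formaldehyde to the only free ortho carbon through a six-membered chelate and a second formaldehyde oxidises the hydroxymethyl intermediate; the para carbon cannot be reached this way and the mildly basic medium spares the acid-labile C4–aryl bond.

Step 6
Reactants: 8 (−)-catechin
Product: 9 5,7,3′,4′-tetra-O-benzyl-(−)-catechin [(2S,3R), free 3-OH]
Conditions: BnBr, K2CO3, DMF, 0 °C → rt, under Ar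
Reagents that add atoms: benzyl bromide, BrCc1ccccc1
Why: Williamson etherification of the four phenols only, as in step 1.

Step 7
Reactants: 9 5,7,3′,4′-tetra-O-benzyl-(−)-catechin
Product: 10 8-bromo-5,7,3′,4′-tetra-O-benzyl-(−)-catechin
Conditions: NBS, CH2Cl2, −78 → 0 °C
Reagents that add atoms: N-bromosuccinimide, O=C1CCC(=O)N1Br
Why: Electrophilic aromatic bromination; in 5,7-dialkoxyflavans C8 is the more reactive of the two free positions of ring A, and one equivalent at low temperature stops at the monobromide.

Step 8
Reactants: 10 8-bromo-5,7,3′,4′-tetra-O-benzyl-(−)-catechin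
Product: 11 8-bromo-3,5,7,3′,4′-penta-O-benzyl-(−)-catechin
Conditions: NaH, BnBr, DMF, 0 °C → rt
Reagents that add atoms: benzyl bromide, BrCc1ccccc1
Why: Williamson etherification of the C3 alkoxide; the aryl bromide is inert to NaH and removal of the last acidic proton prepares the halogen–lithium exchange.

Step 9
Reactants: 11 8-bromo-3,5,7,3′,4′-penta-O-benzyl-(−)-catechin; 7 the salicylaldehyde
Product: 13 benzhydrol [4,6-bis(benzyloxy)-2-hydroxy-3-(hexa-O-benzylgallocatechin-4α-yl)phenyl][3,5,7,3′,4′-penta-O-benzyl-(−)-catechin-8-yl]methanol as both carbinol epimers, via 8-lithio-3,5,7,3′,4′-penta-O-benzyl-(−)-catechin 12 (not isolated)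
Conditions: 11, t-BuLi (2 equiv), THF, −78 °C; then 7 pretreated with NaH (THF, 0 °C), −78 → 0 °C; H2O
Reagents that add atoms: none
Why: Bromine–lithium exchange followed by 1,2-addition of the aryllithium to the aldehyde; converting the phenol into its sodium salt beforehand keeps it from quenching the carbanion, and the new carbinol centre needs no control because it becomes sp2 in step 10.

Step 10
Reactants: 13 the benzhydrol; 14 benzyloxyacetyl chloride
Product: 17 (3S,4S)-3,5,7-tris(benzyloxy)-8-(hexa-O-benzylgallocatechin-4α-yl)-4-[3,5,7,3′,4′-penta-O-benzyl-(−)-catechin-8-yl]chroman-2-one (3,4-cis lactone), via o-quinone methide 15 (not isolated), via benzyloxyketene 16 (not isolated)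
Conditions: pyridinium p-toluenesulfonate (5 mol %), 4 Å molecular sieves, CH2Cl2, rt; then −78 °C, i-Pr2NEt, O-benzoylquinidine (20 mol %), 14 in toluene added slowly, −78 → −40 °C
Reagents that add atoms: none
Why: Acid-catalysed dehydration over sieves converts both epimers of 13 into the push–pull o-quinone methide 15 before any acylating agent is present, so no free phenol remains to be O-acylated. i-Pr2NEt dehydrochlorinates 14 to benzyloxyketene 16, which O-benzoylquinidine captures as the zwitterionic (Z)-acylammonium enolate. Conjugate addition of the enolate α-carbon to the methide carbon of 15 forms C3–C4 and rearomatises ring A; the phenoxide so released attacks the acylammonium carbon in a 6-exo-trig closure that forms O1–C2, closes the lactone ring and returns the catalyst. The closest known reaction type is the cinchona-alkaloid- or N-heterocyclic-carbene-catalysed formal [4+2] annulation of o-quinone methides with ketene-derived enolates, which gives cis-3,4-disubstituted dihydrocoumarins. C3 is set by the catalyst, whose quinoline and benzoate groups cover one face of the enolate; bonding of the methide carbon to the Si face of the α-carbon (O > C1 > H) gives 3S, and the quinine-derived pseudoenantiomer is the immediate alternative should the quinidine series expose the other face. C4 follows from the endo arrangement: with the ammonium group exo, the benzyloxy group of the (Z)-enolate lies under the heterodiene while the aryl group of 15 points outward (the inward geometry is too crowded to react and equilibrates through the zwitterionic form), so that benzyloxy and aryl groups end up cis. The step needs C–C bond formation to outrun ketene dimerisation and needs the kinetic cis lactone to survive; slow addition of 14 at low temperature, the small size of the two-carbon nucleophile and a hindered tertiary amine as the only base secure this.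

Step 11
Reactants: 17 the 3,4-cis lactone
Product: 19 (3S,4S)-2-acetoxy-3,5,7-tris(benzyloxy)-8-(hexa-O-benzylgallocatechin-4α-yl)-4-[3,5,7,3′,4′-penta-O-benzyl-(−)-catechin-8-yl]chromane as both anomers, via diisobutylaluminium hemiacetal 18 (not isolated)
Conditions: i-Bu2AlH, CH2Cl2, −78 °C; then pyridine, 4-(dimethylamino)pyridine, Ac2O, −78 → −20 °C
Reagents that add atoms: acetic anhydride, CC(=O)OC(C)=O
Why: Reductive acetylation of a lactone: one hydride gives the aluminium hemiacetal, which is stable at −78 °C and is acylated in place, so the ring-opened α-benzyloxy aldehyde is never exposed to base and C3 keeps its configuration.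

Step 12
Reactants: 19 the lactol acetate; 20 4-bromo-1,2-bis(benzyloxy)benzene
Product: 23 hexadeca-O-benzyl trimer (perbenzylated gallocatechin-(4α→8)-catechin-(4β→8)-ent-catechin; middle unit 2R,3S,4S), via (3,4-dibenzyloxyphenyl)lithium 21 (not isolated), via (3,4-dibenzyloxyphenyl)zinc chloride 22 (not isolated)
Conditions: 20, n-BuLi, THF, −78 °C; ZnCl2, → 0 °C, solvent exchanged for toluene; then 19, BF3·OEt2, CH2Cl2–toluene, −78 → −20 °C
Reagents that add atoms: none
Why: SN1-type substitution at an anomeric acetate, as in C-aryl glycoside synthesis: BF3 ionises either anomer to the O-aryl oxocarbenium ion and the arylzinc transfers its aryl group to C2. The cis-disposed C3 benzyloxy and pseudoaxial C4 aryl groups block one face, so the aryl group enters trans to both and middle C2 is set as in catechin (2R).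

Step 13
Reactants: 23 the hexadeca-O-benzyl trimer
Product: 24 gallocatechin-(4α→8)-catechin-(4β→8)-ent-catechin (target)
Conditions: H2 (1 atm), Pd(OH)2/C, THF–MeOH–H2O, rt; filtration and freeze-drying under Ar
Reagents that add atoms: none
Why: Hydrogenolysis of all sixteen benzyl ethers under neutral conditions, the established way to unmask perbenzylated oligomeric flavan-3-ols; the diarylmethine C–C bonds and the ring C–O bonds are not cleaved and no stereocentre is touched.

## Compound list

1 | (+)-gallocatechin, (2R,3S) | Oc1cc(O)c2c(c1)O[C@H](c1cc(O)c(O)c(O)c1)[C@@H](O)C2 | starting material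
2 | 5,7,3′,4′,5′-penta-O-benzyl-(+)-gallocatechin | c3ccccc3COc1cc(OCc3ccccc3)c2c(c1)O[C@H](c1cc(OCc3ccccc3)c(OCc3ccccc3)c(OCc3ccccc3)c1)[C@@H](O)C2 | intermediate
3 | (2R,3S,4S)-5,7-bis(benzyloxy)-4-(2-ethoxyethoxy)-2-[3,4,5-tris(benzyloxy)phenyl]chroman-3-ol | c3ccccc3COc1cc(OCc3ccccc3)c2c(c1)O[C@H](c1cc(OCc3ccccc3)c(OCc3ccccc3)c(OCc3ccccc3)c1)[C@@H](O)[C@H]2OCCOCC | intermediate
4 | (2R,3S,4S)-3,5,7-tris(benzyloxy)-4-(2-ethoxyethoxy)-2-[3,4,5-tris(benzyloxy)phenyl]chromane | c3ccccc3COc1cc(OCc3ccccc3)c2c(c1)O[C@H](c1cc(OCc3ccccc3)c(OCc3ccccc3)c(OCc3ccccc3)c1)[C@@H](OCc3ccccc3)[C@H]2OCCOCC | intermediate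
5 | 3,5-bis(benzyloxy)phenol | Oc1cc(OCc2ccccc2)cc(OCc2ccccc2)c1 | starting material
6 | 3,5-bis(benzyloxy)-2-(hexa-O-benzylgallocatechin-4α-yl)phenol (3,4-trans in the flavan) | c3ccccc3COc1cc(OCc3ccccc3)c2c(c1)O[C@H](c1cc(OCc3ccccc3)c(OCc3ccccc3)c(OCc3ccccc3)c1)[C@@H](OCc3ccccc3)[C@@H]2c1c(OCc3ccccc3)cc(OCc3ccccc3)cc1O | intermediate
7 | 4,6-bis(benzyloxy)-2-hydroxy-3-(hexa-O-benzylgallocatechin-4α-yl)benzaldehyde | c3ccccc3COc1cc(OCc3ccccc3)c2c(c1)O[C@H](c1cc(OCc3ccccc3)c(OCc3ccccc3)c(OCc3ccccc3)c1)[C@@H](OCc3ccccc3)[C@@H]2c1c(OCc3ccccc3)cc(OCc3ccccc3)c(C=O)c1O | intermediate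
8 | (−)-catechin, (2S,3R) | Oc1cc(O)c2c(c1)O[C@@H](c1ccc(O)c(O)c1)[C@H](O)C2 | starting material
9 | 5,7,3′,4′-tetra-O-benzyl-(−)-catechin | c3ccccc3COc1cc(OCc3ccccc3)c2c(c1)O[C@@H](c1ccc(OCc3ccccc3)c(OCc3ccccc3)c1)[C@H](O)C2 | intermediate
10 | 8-bromo-5,7,3′,4′-tetra-O-benzyl-(−)-catechin | c3ccccc3COc1cc(OCc3ccccc3)c2c(c1Br)O[C@@H](c1ccc(OCc3ccccc3)c(OCc3ccccc3)c1)[C@H](O)C2 | intermediate
11 | 8-bromo-3,5,7,3′,4′-penta-O-benzyl-(−)-catechin | c3ccccc3COc1cc(OCc3ccccc3)c2c(c1Br)O[C@@H](c1ccc(OCc3ccccc3)c(OCc3ccccc3)c1)[C@H](OCc3ccccc3)C2 | intermediate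
12 | 8-lithio-3,5,7,3′,4′-penta-O-benzyl-(−)-catechin (formed in the flask) | c3ccccc3COc1cc(OCc3ccccc3)c2c(c1[Li])O[C@@H](c1ccc(OCc3ccccc3)c(OCc3ccccc3)c1)[C@H](OCc3ccccc3)C2 | intermediate
13 | benzhydrol: [4,6-bis(benzyloxy)-2-hydroxy-3-(hexa-O-benzylgallocatechin-4α-yl)phenyl][penta-O-benzyl-(−)-catechin-8-yl]methanol, both carbinol epimers | c3ccccc3COc1cc(OCc3ccccc3)c2c(c1)O[C@H](c1cc(OCc3ccccc3)c(OCc3ccccc3)c(OCc3ccccc3)c1)[C@@H](OCc3ccccc3)[C@@H]2c1c(OCc3ccccc3)cc(OCc3ccccc3)c(c1O)C(O)c1c(OCc3ccccc3)cc(OCc3ccccc3)c2c1O[C@@H](c1ccc(OCc3ccccc3)c(OCc3ccccc3)c1)[C@H](OCc3ccccc3)C2 | intermediate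
14 | benzyloxyacetyl chloride | ClC(=O)COCc1ccccc1 | starting material
15 | o-quinone methide: 3,5-bis(benzyloxy)-2-(hexa-O-benzylgallocatechin-4α-yl)-6-[(penta-O-benzyl-(−)-catechin-8-yl)methylidene]cyclohexa-2,4-dien-1-one (formed in the flask) | c3ccccc3COc1cc(OCc3ccccc3)c2c(c1)O[C@H](c1cc(OCc3ccccc3)c(OCc3ccccc3)c(OCc3ccccc3)c1)[C@@H](OCc3ccccc3)[C@@H]2C1=C(OCc3ccccc3)C=C(OCc3ccccc3)C(C1=O)=Cc1c(OCc3ccccc3)cc(OCc3ccccc3)c2c1O[C@@H](c1ccc(OCc3ccccc3)c(OCc3ccccc3)c1)[C@H](OCc3ccccc3)C2 | intermediate
16 | benzyloxyketene (formed in the flask) | O=C=COCc1ccccc1 | intermediate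
17 | (3S,4S)-3,5,7-tris(benzyloxy)-8-(hexa-O-benzylgallocatechin-4α-yl)-4-[penta-O-benzyl-(−)-catechin-8-yl]chroman-2-one, 3,4-cis | c3ccccc3COc1cc(OCc3ccccc3)c2c(c1)O[C@H](c1cc(OCc3ccccc3)c(OCc3ccccc3)c(OCc3ccccc3)c1)[C@@H](OCc3ccccc3)[C@@H]2c1c(OCc3ccccc3)cc(OCc3ccccc3)c2c1OC(=O)[C@@H](OCc3ccccc3)[C@H]2c1c(OCc3ccccc3)cc(OCc3ccccc3)c2c1O[C@@H](c1ccc(OCc3ccccc3)c(OCc3ccccc3)c1)[C@H](OCc3ccccc3)C2 | intermediate
18 | diisobutylaluminium hemiacetal of 17 at C2 (formed in the flask) | c3ccccc3COc1cc(OCc3ccccc3)c2c(c1)O[C@H](c1cc(OCc3ccccc3)c(OCc3ccccc3)c(OCc3ccccc3)c1)[C@@H](OCc3ccccc3)[C@@H]2c1c(OCc3ccccc3)cc(OCc3ccccc3)c2c1OC(O[Al](CC(C)C)CC(C)C)[C@@H](OCc3ccccc3)[C@H]2c1c(OCc3ccccc3)cc(OCc3ccccc3)c2c1O[C@@H](c1ccc(OCc3ccccc3)c(OCc3ccccc3)c1)[C@H](OCc3ccccc3)C2 | intermediate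
19 | (3S,4S)-2-acetoxy-3,5,7-tris(benzyloxy)-8-(hexa-O-benzylgallocatechin-4α-yl)-4-[penta-O-benzyl-(−)-catechin-8-yl]chromane, both anomers | c3ccccc3COc1cc(OCc3ccccc3)c2c(c1)O[C@H](c1cc(OCc3ccccc3)c(OCc3ccccc3)c(OCc3ccccc3)c1)[C@@H](OCc3ccccc3)[C@@H]2c1c(OCc3ccccc3)cc(OCc3ccccc3)c2c1OC(OC(C)=O)[C@@H](OCc3ccccc3)[C@H]2c1c(OCc3ccccc3)cc(OCc3ccccc3)c2c1O[C@@H](c1ccc(OCc3ccccc3)c(OCc3ccccc3)c1)[C@H](OCc3ccccc3)C2 | intermediate
20 | 4-bromo-1,2-bis(benzyloxy)benzene | Brc1ccc(OCc2ccccc2)c(OCc2ccccc2)c1 | starting material
21 | (3,4-dibenzyloxyphenyl)lithium (formed in the flask) | [Li]c1ccc(OCc2ccccc2)c(OCc2ccccc2)c1 | intermediate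
22 | (3,4-dibenzyloxyphenyl)zinc chloride (formed in the flask) | Cl[Zn]c1ccc(OCc2ccccc2)c(OCc2ccccc2)c1 | intermediate
23 | hexadeca-O-benzyl gallocatechin-(4α→8)-catechin-(4β→8)-ent-catechin (middle unit 2R,3S,4S; C2 aryl trans to the cis pair at C3/C4) | c3ccccc3COc1cc(OCc3ccccc3)c2c(c1)O[C@H](c1cc(OCc3ccccc3)c(OCc3ccccc3)c(OCc3ccccc3)c1)[C@@H](OCc3ccccc3)[C@@H]2c1c(OCc3ccccc3)cc(OCc3ccccc3)c2c1O[C@H](c1ccc(OCc3ccccc3)c(OCc3ccccc3)c1)[C@@H](OCc3ccccc3)[C@H]2c1c(OCc3ccccc3)cc(OCc3ccccc3)c2c1O[C@@H](c1ccc(OCc3ccccc3)c(OCc3ccccc3)c1)[C@H](OCc3ccccc3)C2 | intermediate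
24 | gallocatechin-(4α→8)-catechin-(4β→8)-ent-catechin (CNP0155646.2) | Oc1cc(O)c2c(c1)O[C@H](c1cc(O)c(O)c(O)c1)[C@@H](O)[C@@H]2c1c(O)cc(O)c2c1O[C@H](c1ccc(O)c(O)c1)[C@@H](O)[C@H]2c1c(O)cc(O)c2c1O[C@@H](c1ccc(O)c(O)c1)[C@H](O)C2 | target

## Step count and risk

Total: 13 steps. Longest linear sequence: 10 steps (steps 1–5 and 9–13, from 1); the bottom branch (steps 6–8) joins at step 9.

**Step 10 (key step).**
- What may go wrong: the quinone methide 15 is strongly stabilised and flanked by two ortho-disubstituted rings, so conjugate addition may be slower than dimerisation of the ketene. The facial preference of the catalyst may be weakened by the chiral substrate, or the endo preference may be low, which would give the trans lactone. The kinetic cis lactone may epimerise at C3 if the mixture is warmed in the presence of base.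
- Fallback: sets out from 13 and returns at 17. The nucleophile is changed from a catalyst-bound enolate to a preformed silyl ketene acetal and the activation from Lewis base to Brønsted acid. Methyl benzyloxyacetate is converted (LiN(i-Pr)2, Me3SiCl) into [2-(benzyloxy)-1-methoxyethenyl]oxy(trimethyl)silane F1. A chiral phosphoric acid, for example 3,3′-bis(2,4,6-triisopropylphenyl)-1,1′-binaphthyl-2,2′-diyl hydrogen phosphate (one enantiomer, chosen for the required face), dehydrates 13 in the flask and guides the Mukaiyama–Michael addition of F1 to the ion-paired quinone methide. This gives the open-chain methyl 2-benzyloxy-3,3-diarylpropanoate F2 with a free phenol, whose diastereomers can be separated. Acid-catalysed lactonisation of the syn isomer (p-toluenesulfonic acid, toluene) closes O1–C2 and gives 17.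

**Step 12.**
- What may go wrong: facial selectivity at the oxocarbenium ion may be poor. Proton loss from C3 to the enol ether may compete, as may capture of the cation by an electron-rich ring A of a second molecule, if aryl transfer from zinc is slow in the presence of BF3.
- Fallback: sets out from 17 and returns at 23. The ring-closing bond is changed from C2–aryl to O1–C2. Reduction of 17 with i-Bu2AlH and aqueous work-up (potassium sodium tartrate) gives the lactol F3. Addition of 21 (excess, THF, −78 °C) to its hydroxy-aldehyde form gives the phenol diol F4 as carbinol epimers. Acid-mediated cyclodehydration (camphorsulfonic acid, CH2Cl2, 0 °C) proceeds through the benzylic cation stabilised by the 3,4-dibenzyloxyphenyl ring; the phenol closes the pyran with the C2 aryl group equatorial and trans to C3–O, and both epimers of F4 converge on 23.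

**Step 4.**
- What may go wrong: arylation at the para carbon of 5, a second alkylation of the product phenol, arrest at the aryl ether, or incomplete anti selectivity at C4.
- Fallback: sets out from 4 and returns at 7, bypassing 6 and step 5. A symmetric nucleophile removes the regiochemical question. Capture of the C4 cation of 4 by phloroglucinol (excess, BF3·OEt2, THF–CH2Cl2) gives 2-(hexa-O-benzylgallocatechin-4α-yl)benzene-1,3,5-triol F5, in which all ring positions are equivalent. Vilsmeier–Haack formylation (POCl3, DMF; aqueous NaOAc) gives the trihydroxybenzaldehyde F6. Benzylation with two equivalents of BnBr and K2CO3 etherifies the para hydroxyl and the unhindered ortho hydroxyl; the hydroxyl between the formyl and flavanyl groups stays free because it is hindered and hydrogen-bonded to the aldehyde, which is 7.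

**Step 9.**
- What may go wrong: the aryllithium may fail to add to the aldehyde, which is deactivated as its phenoxide and ortho-substituted on both sides. It may instead be quenched by proton transfer from benzylic ether positions.
- Fallback: sets out from 6 and 12 (made from 11) and returns at 13, bypassing step 5. The polarity is inverted. Quenching 12 with N,N-dimethylformamide gives 3,5,7,3′,4′-penta-O-benzyl-(−)-catechin-8-carbaldehyde F7. Phenol 6 is converted into its bromomagnesium phenoxide (EtMgBr, toluene) and undergoes ortho-specific hydroxyalkylation with F7 through a magnesium chelate, which gives 13 directly.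

## Further compounds

F1 | step 10 | [2-(benzyloxy)-1-methoxyethenyl]oxy(trimethyl)silane (geometry as formed) | COC(O[Si](C)(C)C)=COCc1ccccc1
F2 | step 10 | methyl (2S,3R)-2-benzyloxy-3-[4,6-bis(benzyloxy)-2-hydroxy-3-(hexa-O-benzylgallocatechin-4α-yl)phenyl]-3-[penta-O-benzyl-(−)-catechin-8-yl]propanoate | c3ccccc3COc1cc(OCc3ccccc3)c2c(c1)O[C@H](c1cc(OCc3ccccc3)c(OCc3ccccc3)c(OCc3ccccc3)c1)[C@@H](OCc3ccccc3)[C@@H]2c1c(OCc3ccccc3)cc(OCc3ccccc3)c(c1O)[C@@H]([C@H](OCc3ccccc3)C(=O)OC)c1c(OCc3ccccc3)cc(OCc3ccccc3)c2c1O[C@@H](c1ccc(OCc3ccccc3)c(OCc3ccccc3)c1)[C@H](OCc3ccccc3)C2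
F3 | step 12 | lactol: (3S,4S)-3,5,7-tris(benzyloxy)-8-(hexa-O-benzylgallocatechin-4α-yl)-4-[penta-O-benzyl-(−)-catechin-8-yl]chroman-2-ol, both anomers | c3ccccc3COc1cc(OCc3ccccc3)c2c(c1)O[C@H](c1cc(OCc3ccccc3)c(OCc3ccccc3)c(OCc3ccccc3)c1)[C@@H](OCc3ccccc3)[C@@H]2c1c(OCc3ccccc3)cc(OCc3ccccc3)c2c1OC(O)[C@@H](OCc3ccccc3)[C@H]2c1c(OCc3ccccc3)cc(OCc3ccccc3)c2c1O[C@@H](c1ccc(OCc3ccccc3)c(OCc3ccccc3)c1)[C@H](OCc3ccccc3)C2
F4 | step 12 | phenol diol: 2-benzyloxy-1-(3,4-dibenzyloxyphenyl)-3-[4,6-bis(benzyloxy)-2-hydroxy-3-(hexa-O-benzylgallocatechin-4α-yl)phenyl]-3-[penta-O-benzyl-(−)-catechin-8-yl]propan-1-ol, both carbinol epimers | c3ccccc3COc1cc(OCc3ccccc3)c2c(c1)O[C@H](c1cc(OCc3ccccc3)c(OCc3ccccc3)c(OCc3ccccc3)c1)[C@@H](OCc3ccccc3)[C@@H]2c1c(OCc3ccccc3)cc(OCc3ccccc3)c(c1O)[C@@H]([C@H](OCc3ccccc3)C(O)c1ccc(OCc3ccccc3)c(OCc3ccccc3)c1)c1c(OCc3ccccc3)cc(OCc3ccccc3)c2c1O[C@@H](c1ccc(OCc3ccccc3)c(OCc3ccccc3)c1)[C@H](OCc3ccccc3)C2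
F5 | step 4 | 2-(hexa-O-benzylgallocatechin-4α-yl)benzene-1,3,5-triol | c3ccccc3COc1cc(OCc3ccccc3)c2c(c1)O[C@H](c1cc(OCc3ccccc3)c(OCc3ccccc3)c(OCc3ccccc3)c1)[C@@H](OCc3ccccc3)[C@@H]2c1c(O)cc(O)cc1O
F6 | step 4 | 2,4,6-trihydroxy-3-(hexa-O-benzylgallocatechin-4α-yl)benzaldehyde | c3ccccc3COc1cc(OCc3ccccc3)c2c(c1)O[C@H](c1cc(OCc3ccccc3)c(OCc3ccccc3)c(OCc3ccccc3)c1)[C@@H](OCc3ccccc3)[C@@H]2c1c(O)cc(O)c(C=O)c1O
F7 | step 9 | 3,5,7,3′,4′-penta-O-benzyl-(−)-catechin-8-carbaldehyde | c3ccccc3COc1cc(OCc3ccccc3)c2c(c1C=O)O[C@@H](c1ccc(OCc3ccccc3)c(OCc3ccccc3)c1)[C@H](OCc3ccccc3)C2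
A1 | alternative 1 | 3,4-cis 4-aryl tetra-O-benzylcatechin whose aryl group is methyl 2,4,6-trihydroxybenzoate | c3ccccc3COc1cc(OCc3ccccc3)c2c(c1)O[C@H](c1ccc(OCc3ccccc3)c(OCc3ccccc3)c1)[C@@H](O)[C@H]2c1c(O)cc(O)c(C(=O)OC)c1O
A2 | alternative 1 | γ-lactone cis-fused across O3/C4 of tetra-O-benzylcatechin with a C(=O)CH2C(=O)CH2CO2Me chain on its α-carbon | c3ccccc3COc1cc(OCc3ccccc3)c2c(c1)O[C@H](c1ccc(OCc3ccccc3)c(OCc3ccccc3)c1)[C@H]1OC(=O)C(C(=O)CC(=O)CC(=O)OC)[C@@H]21
A3 | alternative 2 | benzyl-protected trimer with free top C3–OH | c3ccccc3COc1cc(OCc3ccccc3)c2c(c1)O[C@H](c1cc(OCc3ccccc3)c(OCc3ccccc3)c(OCc3ccccc3)c1)[C@@H](O)[C@@H]2c1c(OCc3ccccc3)cc(OCc3ccccc3)c2c1O[C@H](c1ccc(OCc3ccccc3)c(OCc3ccccc3)c1)[C@@H](OCc3ccccc3)[C@H]2c1c(OCc3ccccc3)cc(OCc3ccccc3)c2c1O[C@@H](c1ccc(OCc3ccccc3)c(OCc3ccccc3)c1)[C@H](OCc3ccccc3)C2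
A4 | alternative 2 | E-configured aryl allyl ether: 3,5-bis(benzyloxy)phenyl ether of the 1-(3,4,5-tribenzyloxyphenyl)allyl alcohol whose alkene terminus is C8 of the protected middle–bottom dimer | c3ccccc3COc1cc(OCc3ccccc3)cc(c1)O[C@H](c1cc(OCc3ccccc3)c(OCc3ccccc3)c(OCc3ccccc3)c1)/C=C/c1c(OCc3ccccc3)cc(OCc3ccccc3)c2c1O[C@H](c1ccc(OCc3ccccc3)c(OCc3ccccc3)c1)[C@@H](OCc3ccccc3)[C@H]2c1c(OCc3ccccc3)cc(OCc3ccccc3)c2c1O[C@@H](c1ccc(OCc3ccccc3)c(OCc3ccccc3)c1)[C@H](OCc3ccccc3)C2
A5 | alternative 3 | benzyl-protected trimer with a pinacolboryl group at top C3 | c3ccccc3COc1cc(OCc3ccccc3)c2c(c1)O[C@H](c1cc(OCc3ccccc3)c(OCc3ccccc3)c(OCc3ccccc3)c1)[C@@H](B4OC(C)(C)C(C)(C)O4)[C@@H]2c1c(OCc3ccccc3)cc(OCc3ccccc3)c2c1O[C@H](c1ccc(OCc3ccccc3)c(OCc3ccccc3)c1)[C@@H](OCc3ccccc3)[C@H]2c1c(OCc3ccccc3)cc(OCc3ccccc3)c2c1O[C@@H](c1ccc(OCc3ccccc3)c(OCc3ccccc3)c1)[C@H](OCc3ccccc3)C2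
A6 | alternative 3 | benzhydrol: [2-hydroxy-4,6-bis(benzyloxy)phenyl][C8 of the protected middle–bottom dimer]methanol | Oc1cc(OCc3ccccc3)cc(OCc3ccccc3)c1C(O)c1c(OCc3ccccc3)cc(OCc3ccccc3)c2c1O[C@H](c1ccc(OCc3ccccc3)c(OCc3ccccc3)c1)[C@@H](OCc3ccccc3)[C@H]2c1c(OCc3ccccc3)cc(OCc3ccccc3)c2c1O[C@@H](c1ccc(OCc3ccccc3)c(OCc3ccccc3)c1)[C@H](OCc3ccccc3)C2
A7 | alternative 3 | (E)-2-(3,4,5-tribenzyloxyphenyl)vinylboronic acid pinacol ester | CC1(C)OB(/C=C/c2cc(OCc3ccccc3)c(OCc3ccccc3)c(OCc3ccccc3)c2)OC1(C)C
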